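**Plan**

1. The target is read as a 2,3‑seco ent‑13‑epi‑manoyl oxide: a trans‑fused oxadecalin whose carbocycle (ring B, C5–C10 in labdane numbering) carries the two arms left by a cleaved ring A.
2. Retrosynthetic cuts, in order: the C8–O ether bond (hydroalkoxylation of a C8=C17 methylidene by the C13 alcohol); C17 (methylenation of a C8 ketone); the C9–C10 bond, by the reverse of a 1,2‑shift, which contracts ring B to a cyclopentanol (C5, C6, C7, C8, C10) with C9 as an exocyclic alkenyl carbon; C8–C9 (acetylide + cyclopentanone); C10–C1 and C5–C4 (enolate alkylation and conjugate addition on 2‑methylcyclopentenone).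
3. The feature that allows the ring expansion: C9 lies between C8, which carries oxygen, and the quaternary C10. Ring B is therefore a cyclopentanone (C8=O next to C10) into which C9, with the whole C11–C16 chain, is inserted by migration of the C8–C10 bond.
4. Forward order: three‑component assembly of the cyclopentanone; (R)‑linalool cut down to a C7 enyne; acetylide addition; semihydrogenation; bromonium‑triggered ring expansion (ring B); debromination; methylenation; closure of the pyran ring; selective saponification.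
5. Stereochemistry: C5 from the chiral Lewis acid; C10 from C5 (alkylation anti); C13 from (R)‑linalool; C9 from the stereospecific shift, steered by the temporary C8 carbinol and the Z‑alkene; C8 from equatorial C–O bond formation opposite the axial C10 methyl.

Key step: step 7

Remark: atoms are numbered as in labdanes (C17 = methyl on C8, C20 = methyl on C10, C16 = methyl on C13). The (S)‑catalyst of step 1 is assumed to give (5S) by analogy with cycloalkenones that lack the α‑methyl group; if the opposite sense is found, the (R)‑catalyst is used.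

**Step 1**
Reactants: 1 2‑methylcyclopent‑2‑en‑1‑one; 2 1‑methoxy‑2‑methyl‑1‑(trimethylsilyloxy)prop‑1‑ene; 3 methyl bromoacetate
Product: 5 methyl 2‑[(1R,2S)‑2‑(1‑methoxy‑2‑methyl‑1‑oxopropan‑2‑yl)‑1‑methyl‑5‑oxocyclopentyl]acetate, via silyl enol ether 4 (not isolated)
Conditions: 1, 2 (1.1 equiv), (S)‑3,3‑diphenyl‑1‑(2‑methylphenyl)tetrahydro‑1H,3H‑pyrrolo[1,2‑c][1,3,2]oxazaborole/HNTf2 (20 mol%), Ph3PO (25 mol%), toluene, −20 °C; then evaporate, THF, 3, Bu4N[Ph3SiF2], −78 °C → rt
Reagents that add atoms: none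
Why: An enantioselective Mukaiyama–Michael addition catalysed by the chiral oxazaborolidinium Lewis acid should set C5 and leave the regio‑defined tetrasubstituted silyl enol ether; fluoride turns it into an ammonium enolate that is C‑alkylated anti to the bulky C5 substituent, creating the quaternary C10 (three‑component conjugate addition/enolate trapping).

**Step 2**
Reactants: 6 (R)‑(−)‑linalool
Product: 7 tert‑butyl{[(3R)‑3,7‑dimethylocta‑1,6‑dien‑3‑yl]oxy}dimethylsilane
Conditions: TBSOTf, 2,6‑lutidine, CH2Cl2, 0 °C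
Reagents that add atoms: tert‑butyldimethylsilyl trifluoromethanesulfonate, CC(C)(C)[Si](C)(C)OS(=O)(=O)C(F)(F)F
Why: Silylation of the tertiary allylic alcohol with a silyl triflate is standard and leaves the future C13 centre untouched.

**Step 3**
Reactants: 7 silyl ether of linalool
Product: 8 (4R)‑4‑[(tert‑butyldimethylsilyl)oxy]‑4‑methylhex‑5‑enal
Conditions: O3 (1 equiv), pyridine, CH2Cl2, −78 °C (Sudan Red 7B end point); then Me2S
Reagents that add atoms: ozone, [O-][O+]=O
Why: Ozonolysis should cleave the electron‑rich trisubstituted alkene well before the vinyl group, which is deactivated and shielded by the neighbouring silyloxy‑bearing quaternary carbon; the aldehyde carbon is the future C9.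

**Step 4**
Reactants: 8 aldehyde
Product: 10 tert‑butyldimethyl{[(3R)‑3‑methylhex‑1‑en‑5‑yn‑3‑yl]oxy}silane, via alkenyl nonaflate 9 (not isolated)
Conditions: C4F9SO2F, phosphazene base P2‑Et (2.5 equiv), DMF, −30 °C → rt
Reagents that add atoms: none
Why: O‑Sulfonylation of the aldehyde enolate followed by E2 elimination of the alkenyl nonaflate is a one‑pot conversion of an enolizable aldehyde into the terminal alkyne of the same carbon count (C9≡C11).

**Step 5**
Reactants: 10 enyne; 5 keto diester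
Product: 12 methyl 2‑[(1R,2R,5S)‑2‑{(4R)‑4‑[(tert‑butyldimethylsilyl)oxy]‑4‑methylhex‑5‑en‑1‑yn‑1‑yl}‑2‑hydroxy‑5‑(1‑methoxy‑2‑methyl‑1‑oxopropan‑2‑yl)‑1‑methylcyclopentyl]acetate, via lithium acetylide 11 (not isolated)
Conditions: 10, n‑BuLi (1.0 equiv), THF, −78 °C; then 5, −78 → −40 °C; aq NH4Cl
Reagents that add atoms: none
Why: A lithium acetylide adds to the ketone much faster than to the esters at −78 °C and should attack the face anti to the pseudo‑axial C10 methyl (as an angular methyl directs addition to a hydrindanone), so the C8 hydroxyl ends trans to the CH2CO2Me arm and cannot lactonize.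

**Step 6**
Reactants: 12 propargylic alcohol
Product: 13 methyl 2‑[(1R,2S,5S)‑2‑{(1Z,4R)‑4‑[(tert‑butyldimethylsilyl)oxy]‑4‑methylhexa‑1,5‑dien‑1‑yl}‑2‑hydroxy‑5‑(1‑methoxy‑2‑methyl‑1‑oxopropan‑2‑yl)‑1‑methylcyclopentyl]acetate
Conditions: H2 (1 atm), Pd/CaCO3 poisoned with Pb(OAc)2, quinoline, EtOAc, rt
Reagents that add atoms: none
Why: Lindlar semihydrogenation adds H2 syn to the alkyne and should give the Z‑alkene without touching the hindered vinyl group.

**Step 7**
Reactants: 13 Z‑allylic cyclopentanol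
Product: 14 methyl 2‑[(1R,2S,6S)‑2‑{(1S,3R)‑1‑bromo‑3‑[(tert‑butyldimethylsilyl)oxy]‑3‑methylpent‑4‑en‑1‑yl}‑6‑(1‑methoxy‑2‑methyl‑1‑oxopropan‑2‑yl)‑1‑methyl‑3‑oxocyclohexyl]acetate
Conditions: NBS, propylene oxide, CH2Cl2/i‑PrOH, −40 → 0 °C
Reagents that add atoms: N‑bromosuccinimide, O=C1CCC(=O)N1Br
Why: NBS delivers Br+ to the C9=C11 alkene and, as the bromonium ion opens, the C8–C10 ring bond shifts from C8 to C9 while the carbinol becomes the C8 ketone; this is a halonium‑induced semipinacol rearrangement, whose closest precedents are the hypochlorite‑ and NBS‑induced ring expansions of 1‑alkenylcycloalkanols to 2‑(haloalkyl)cycloalkanones. Ring B is closed by a 1,2‑alkyl shift, that is a one‑carbon ring expansion of the cyclopentane into the cyclohexanone, not by a cyclization. C9 is set stereospecifically: allylic 1,3‑strain of the Z‑alkene holds the C8–O bond in the alkene plane, so the two ring bonds lie above and below the π system; bromine attacks the face flanked by the C7 methylene and C10 enters C9 from the opposite face with retention at C10, which places C11 cis to the C10 methyl, while C11 (anti addition) is a temporary centre removed in step 8. The selectivity needed is migration of C10 and not of C7, and it is secured twice: the quaternary carbon is the better migrating group, and the alkene face anti to it is the only open one because the other is covered by C10 and its CH2CO2Me arm. Propylene oxide scavenges HBr, the silyl ether keeps the C13 oxygen from opening the bromonium ion, and the terminal vinyl group is the less nucleophilic alkene.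

**Step 8**
Reactants: 14 β‑bromo ketone
Product: 15 methyl 2‑[(1R,2S,6S)‑2‑{(3R)‑3‑[(tert‑butyldimethylsilyl)oxy]‑3‑methylpent‑4‑en‑1‑yl}‑6‑(1‑methoxy‑2‑methyl‑1‑oxopropan‑2‑yl)‑1‑methyl‑3‑oxocyclohexyl]acetate
Conditions: Bu3SnH (0.3 M), AIBN (cat.), benzene, 80 °C
Reagents that add atoms: none
Why: Radical chain debromination replaces the C11 bromine by hydrogen under neutral conditions that leave the epimerizable C9 untouched; the high stannane concentration should outrun a 1,2‑acyl shift of the β‑keto radical.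

**Step 9**
Reactants: 15 ketone
Product: 16 methyl 2‑[(1S,2R,6S)‑2‑{(3R)‑3‑[(tert‑butyldimethylsilyl)oxy]‑3‑methylpent‑4‑en‑1‑yl}‑6‑(1‑methoxy‑2‑methyl‑1‑oxopropan‑2‑yl)‑1‑methyl‑3‑methylidenecyclohexyl]acetate
Conditions: Zn, CH2Br2, TiCl4, THF/CH2Cl2, 0 °C → rt
Reagents that add atoms: dibromomethane, BrCBr
Why: Lombardo–Takai methylenation is non‑basic, so it should convert the hindered C8 ketone into the C8=C17 methylidene without epimerizing C9 and without touching the esters.

**Step 10**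
Reactants: 16 silyl ether
Product: 17 methyl 2‑[(1S,2R,6S)‑2‑[(3R)‑3‑hydroxy‑3‑methylpent‑4‑en‑1‑yl]‑6‑(1‑methoxy‑2‑methyl‑1‑oxopropan‑2‑yl)‑1‑methyl‑3‑methylidenecyclohexyl]acetate
Conditions: Bu4NF, THF, 45 °C
Reagents that add atoms: none
Why: Fluoride cleaves the tertiary silyl ether and frees the C13 hydroxyl for ring closure.

**Step 11**
Reactants: 17 dienol
Product: 18 methyl 2‑[(2R,4aS,5R,6S,8aS)‑2‑ethenyl‑6‑(1‑methoxy‑2‑methyl‑1‑oxopropan‑2‑yl)‑2,5,8a‑trimethyloctahydro‑2H‑chromen‑5‑yl]acetate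
Conditions: [N,N′‑bis(3,5‑di‑tert‑butylsalicylidene)‑1,2‑cyclohexanediaminato]cobalt (divalent cobalt, 3 mol%), N‑fluoro‑2,4,6‑trimethylpyridinium triflate, PhSiH3, PhCF3, rt
Reagents that add atoms: none
Why: Cobalt‑hydride hydrogen‑atom transfer to C17 of the 1,1‑disubstituted alkene gives the tertiary C8 radical, which is oxidized and captured by the C13 hydroxyl (Markovnikov intramolecular hydroalkoxylation by radical–polar crossover); C–O bond formation should be equatorial, opposite the axial C10 methyl, giving the trans‑fused pyran, and no C17‑centred radical arises that could cyclize onto the syn‑axial vinyl group.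

**Step 12**
Reactants: 18 diester
Product: 19 2‑[(2R,4aS,5R,6S,8aS)‑2‑ethenyl‑6‑(1‑methoxy‑2‑methyl‑1‑oxopropan‑2‑yl)‑2,5,8a‑trimethyloctahydro‑2H‑chromen‑5‑yl]acetic acid (target)
Conditions: LiOH, THF/MeOH/H2O, rt; then 1 M HCl to pH 4, 0 °C
Reagents that add atoms: lithium hydroxide, [Li+].[OH-]
Why: Saponification should take only the CH2CO2Me ester, because the α,α‑dimethyl ester on the ring methine is pivalate‑like and inert to hydroxide at room temperature; the base‑stable allylic ether is exposed to acid only briefly and cold.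

**Compound list**

1 | 2‑methylcyclopent‑2‑en‑1‑one | CC1=CCCC1=O | starting material
2 | 1‑methoxy‑2‑methyl‑1‑(trimethylsilyloxy)prop‑1‑ene | COC(O[Si](C)(C)C)=C(C)C | starting material
3 | methyl bromoacetate | COC(=O)CBr | starting material
4 | methyl 2‑methyl‑2‑[(1S)‑2‑methyl‑3‑(trimethylsilyloxy)cyclopent‑2‑en‑1‑yl]propanoate | C[Si](C)(C)OC1=C(C)[C@@H](C(C)(C)C(=O)OC)CC1 | intermediate (not isolated)
5 | methyl 2‑[(1R,2S)‑2‑(1‑methoxy‑2‑methyl‑1‑oxopropan‑2‑yl)‑1‑methyl‑5‑oxocyclopentyl]acetate | O=C1[C@](C)(CC(=O)OC)[C@@H](C(C)(C)C(=O)OC)CC1 | intermediate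
6 | (R)‑(−)‑linalool, (3R)‑3,7‑dimethylocta‑1,6‑dien‑3‑ol | C=C[C@](C)(O)CCC=C(C)C | starting material
7 | tert‑butyl{[(3R)‑3,7‑dimethylocta‑1,6‑dien‑3‑yl]oxy}dimethylsilane | C=C[C@](C)(O[Si](C)(C)C(C)(C)C)CCC=C(C)C | intermediate
8 | (4R)‑4‑[(tert‑butyldimethylsilyl)oxy]‑4‑methylhex‑5‑enal | C=C[C@](C)(O[Si](C)(C)C(C)(C)C)CCC=O | intermediate
9 | (4R)‑4‑[(tert‑butyldimethylsilyl)oxy]‑4‑methylhexa‑1,5‑dien‑1‑yl nonafluorobutane‑1‑sulfonate (E/Z mixture) | C=C[C@](C)(O[Si](C)(C)C(C)(C)C)CC=COS(=O)(=O)C(F)(F)C(F)(F)C(F)(F)C(F)(F)F | intermediate (not isolated)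
10 | tert‑butyldimethyl{[(3R)‑3‑methylhex‑1‑en‑5‑yn‑3‑yl]oxy}silane | C=C[C@](C)(O[Si](C)(C)C(C)(C)C)CC#C | intermediate
11 | lithium acetylide of 10 | C=C[C@](C)(O[Si](C)(C)C(C)(C)C)CC#C[Li] | intermediate (not isolated)
12 | methyl 2‑[(1R,2R,5S)‑2‑{(4R)‑4‑[(tert‑butyldimethylsilyl)oxy]‑4‑methylhex‑5‑en‑1‑yn‑1‑yl}‑2‑hydroxy‑5‑(1‑methoxy‑2‑methyl‑1‑oxopropan‑2‑yl)‑1‑methylcyclopentyl]acetate | O[C@@]1(C#CC[C@@](C)(O[Si](C)(C)C(C)(C)C)C=C)[C@](C)(CC(=O)OC)[C@@H](C(C)(C)C(=O)OC)CC1 | intermediate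
13 | methyl 2‑[(1R,2S,5S)‑2‑{(1Z,4R)‑4‑[(tert‑butyldimethylsilyl)oxy]‑4‑methylhexa‑1,5‑dien‑1‑yl}‑2‑hydroxy‑5‑(1‑methoxy‑2‑methyl‑1‑oxopropan‑2‑yl)‑1‑methylcyclopentyl]acetate | O[C@@]1(/C=C\C[C@@](C)(O[Si](C)(C)C(C)(C)C)C=C)[C@](C)(CC(=O)OC)[C@@H](C(C)(C)C(=O)OC)CC1 | intermediate
14 | methyl 2‑[(1R,2S,6S)‑2‑{(1S,3R)‑1‑bromo‑3‑[(tert‑butyldimethylsilyl)oxy]‑3‑methylpent‑4‑en‑1‑yl}‑6‑(1‑methoxy‑2‑methyl‑1‑oxopropan‑2‑yl)‑1‑methyl‑3‑oxocyclohexyl]acetate | O=C1[C@@H]([C@@H](Br)C[C@@](C)(O[Si](C)(C)C(C)(C)C)C=C)[C@](C)(CC(=O)OC)[C@@H](C(C)(C)C(=O)OC)CC1 | intermediate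
15 | methyl 2‑[(1R,2S,6S)‑2‑{(3R)‑3‑[(tert‑butyldimethylsilyl)oxy]‑3‑methylpent‑4‑en‑1‑yl}‑6‑(1‑methoxy‑2‑methyl‑1‑oxopropan‑2‑yl)‑1‑methyl‑3‑oxocyclohexyl]acetate | O=C1[C@@H](CC[C@@](C)(O[Si](C)(C)C(C)(C)C)C=C)[C@](C)(CC(=O)OC)[C@@H](C(C)(C)C(=O)OC)CC1 | intermediate
16 | methyl 2‑[(1S,2R,6S)‑2‑{(3R)‑3‑[(tert‑butyldimethylsilyl)oxy]‑3‑methylpent‑4‑en‑1‑yl}‑6‑(1‑methoxy‑2‑methyl‑1‑oxopropan‑2‑yl)‑1‑methyl‑3‑methylidenecyclohexyl]acetate | C=C1[C@@H](CC[C@@](C)(O[Si](C)(C)C(C)(C)C)C=C)[C@](C)(CC(=O)OC)[C@@H](C(C)(C)C(=O)OC)CC1 | intermediate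
17 | methyl 2‑[(1S,2R,6S)‑2‑[(3R)‑3‑hydroxy‑3‑methylpent‑4‑en‑1‑yl]‑6‑(1‑methoxy‑2‑methyl‑1‑oxopropan‑2‑yl)‑1‑methyl‑3‑methylidenecyclohexyl]acetate | C=C1[C@@H](CC[C@@](C)(O)C=C)[C@](C)(CC(=O)OC)[C@@H](C(C)(C)C(=O)OC)CC1 | intermediate
18 | methyl 2‑[(2R,4aS,5R,6S,8aS)‑2‑ethenyl‑6‑(1‑methoxy‑2‑methyl‑1‑oxopropan‑2‑yl)‑2,5,8a‑trimethyloctahydro‑2H‑chromen‑5‑yl]acetate | C=C[C@@]1(C)CC[C@H]2[C@](C)(CC(=O)OC)[C@@H](C(C)(C)C(=O)OC)CC[C@]2(C)O1 | intermediate
19 | 2‑[(2R,4aS,5R,6S,8aS)‑2‑ethenyl‑6‑(1‑methoxy‑2‑methyl‑1‑oxopropan‑2‑yl)‑2,5,8a‑trimethyloctahydro‑2H‑chromen‑5‑yl]acetic acid | C=C[C@@]1(C)CC[C@H]2[C@](C)(CC(=O)O)[C@@H](C(C)(C)C(=O)OC)CC[C@]2(C)O1 | target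

**Step count**

Total: 12 steps. Longest linear sequence: 11 steps (6 → 19, steps 2–12); the cyclopentanone branch joins after 1 step.

**Steps most likely to fail, with fallbacks**

Step 1. The risk is loss of enantiocontrol, or the opposite sense, in the conjugate addition: an α‑methyl enone cannot bind the oxazaborolidinium ion as an unsubstituted cycloalkenone does, and some O‑alkylation of the ammonium enolate may occur. The fallback sets out from 1, 2 and 3. The Mukaiyama–Michael addition is run with an achiral acid (HNTf2, cat., CH2Cl2, −78 °C) and the silyl enol ether is alkylated as before. This should give the trans keto diester as the racemate, that is 5 together with its enantiomer methyl 2‑[(1S,2R)‑2‑(1‑methoxy‑2‑methyl‑1‑oxopropan‑2‑yl)‑1‑methyl‑5‑oxocyclopentyl]acetate F1. The two are separated by preparative chromatography on a chiral stationary phase, and the route is rejoined at 5.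

Step 7. The risks are migration of the C7 methylene in place of C10, capture of the bromonium ion by the carbinol oxygen or by the solvent, and loss of HBr from the product. The fallback sets out from 13. Hydroxyl‑directed epoxidation (VO(acac)2, tetravalent vanadium, t‑BuOOH, toluene) should give the cis‑9,11‑epoxide of 13 F2, with the epoxide oxygen on the alkene face next to C7. A 2,3‑epoxy alcohol semipinacol rearrangement (BF3·OEt2, CH2Cl2, −78 °C) moves C10 to C9 anti to the C9–O bond and should give the 11‑hydroxy analogue of 14 F3. Mesylation and elimination (MsCl, Et3N; DBU) give the 9(11)‑en‑8‑one F4. Conjugate reduction with [(Ph3P)CuH]6 (monovalent copper), followed by protonation of the C8 enolate at C9 from the face opposite the axial C10 methyl, returns to the route at 15.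

Step 11. The risks are hydrogen‑atom transfer to the vinyl group and C–O bond formation on the wrong face of C8. The fallback sets out from 17 and uses the polar, biomimetic closure: catalytic TfOH, CH2Cl2, −78 °C, protonates C17 and the C13 hydroxyl captures the tertiary C8 cation equatorially. Any C13 epimer formed by ionization of the allylic alcohol would be removed by chromatography. No new compound is made, and the route is rejoined at 18.

**Further compounds**

F1 | step 1 | methyl 2‑[(1S,2R)‑2‑(1‑methoxy‑2‑methyl‑1‑oxopropan‑2‑yl)‑1‑methyl‑5‑oxocyclopentyl]acetate (enantiomer of 5) | O=C1[C@@](C)(CC(=O)OC)[C@H](C(C)(C)C(=O)OC)CC1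
F2 | step 7 | cis‑9,11‑epoxide of 13 (epoxy alcohol) | O[C@@]1([C@H]2O[C@H]2C[C@@](C)(O[Si](C)(C)C(C)(C)C)C=C)[C@](C)(CC(=O)OC)[C@@H](C(C)(C)C(=O)OC)CC1
F3 | step 7 | 11‑hydroxy analogue of 14 (β‑hydroxy ketone, OH in place of Br) | O=C1[C@@H]([C@@H](O)C[C@@](C)(O[Si](C)(C)C(C)(C)C)C=C)[C@](C)(CC(=O)OC)[C@@H](C(C)(C)C(=O)OC)CC1
F4 | step 7 | 9(11)‑en‑8‑one, methyl 2‑[(1R,6S)‑2‑{(Z,3R)‑3‑[(tert‑butyldimethylsilyl)oxy]‑3‑methylpent‑4‑en‑1‑ylidene}‑6‑(1‑methoxy‑2‑methyl‑1‑oxopropan‑2‑yl)‑1‑methyl‑3‑oxocyclohexyl]acetate | O=C1/C(=C\C[C@@](C)(O[Si](C)(C)C(C)(C)C)C=C)[C@](C)(CC(=O)OC)[C@@H](C(C)(C)C(=O)OC)CC1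
F0 | step 11 | none | none
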